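# Proposed synthesis of Kushenol V by palladium-catalysed closure of the O1–C8a bond

## The problem

Kushenol V (21) is a (2S)-flavanone: benzene ring A (C4a–C8a) is fused to dihydropyranone ring C, and a second arene, ring B, sits on C2. Ring A is a fully differentiated phloroglucinol, with hydroxyls on C5 and C7, a 3-methylbut-2-enyl (prenyl) group on C6 between them, hydrogen on C8 and the ring oxygen O1 on C8a. Ring B carries hydroxyls on C2' and C4' and a methoxy group on C5'.

The only stereocentre is C2, which is benzylic, bound to O1 and β to the C4 carbonyl. Nothing else in the molecule can direct it, so it must come from a reagent. A temporary centre at C4 can help purification but cannot be relied on for induction.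

Once the flavanone exists, C2 is fragile. Base opens ring C by retro-oxa-Michael reaction to the achiral 2'-hydroxychalcone, and acid can ionise C2–O1 because the C2' and C4' oxygens stabilise the benzylic cation. The prenyl group rules out hydrogenolysis, free borane, peracids and strong acid (it cyclises onto the C5 or C7 hydroxyl). The 6-prenyl rather than 8-prenyl pattern requires that the three oxygens of ring A are told apart with certainty.

The feature that makes the key step possible is that O1 links an sp2 carbon (C8a) to a secondary benzylic carbinol carbon (C2). The C2–O bond can therefore be made as an open-chain alcohol of defined configuration, and ring C closed on the aryl side through O1–C8a without breaking any bond to C2. Because C8a is para to C6, the ring A building block derives from a mirror-symmetric 4-prenylphenol whose single free hydroxyl marks the future C8a.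

## Retrosynthesis

**21 ⇒ 20.** The four phenolic O–H bonds are traced back to methoxymethyl (MOM) ethers. Benzyl ethers would need hydrogenolysis, which the prenyl alkene does not survive. Methyl ethers could not be distinguished from the C5' methoxy group. Aryl silyl ethers would not last through carbonate at 70 °C and fluoride. MOM ethers also serve as directing groups for the lithiation that places the prenyl group. The forward step needs an acetal cleavage mild enough to spare the prenyl group and C2.

**20 ⇒ 19 ⇒ 18.** The C4 carbonyl is taken back to a carbinol (19) and its tert-butyldimethylsilyl ether (18). A ketone at C4 in the open-chain stage would make the precursor a β-hydroxy ketone, which dehydrates to a chalcone under the base of the ring closure. The price is two extra operations, a desilylation and an oxidation, both of which must avoid strong acid or base.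

**18 ⇒ 17.** The O1–C8a bond is cut, giving the aryl triflate 17 with a free (S)-carbinol at the future C2. The neighbouring cuts are weaker:
- C2–O1 (Mitsunobu or oxa-Michael closure) makes or inverts the stereocentre in the ring-forming event at an electron-rich benzylic carbon, where SN1 leakage and reversibility threaten the configuration.
- C4–C4a (acylation of ring A) reintroduces the C6/C8 regiochemistry problem.

The chosen cut removes ring C entirely and leaves an acyclic chain whose carbinol is only a nucleophile. The forward reaction must have C–O reductive elimination at palladium outrun β-hydride elimination.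

**17 ⇒ 16.** The C2–H bond is cut: the carbinol comes from aryl ketone 16 by oxazaborolidine-catalysed reduction, which is highly reliable for aryl alkyl ketones. Setting C2 by an aldol in the opposite sense (ring A ketone plus ring B aldehyde) would rest the enantiopurity on a less selective reaction and leave a C4 ketone to mask. The reduction must tolerate the prenyl alkene, so catecholborane replaces free borane as the hydride source.

**16 ⇒ 15 ⇒ 13 + 9.** After removal of the silyl group, the C3–C4 bond is cut by an aldol disconnection into methyl ketone 13 (ring B) and aldehyde 9 (ring A). This splits the molecule into two arenes of similar size. The C4 configuration is lost later, but a defined C4 in 15 is useful: the minor C2 epimer from the reduction is then a diastereomer that can be removed, so two imperfect selectivities multiply. The forward step needs enolisation of an aryl methyl ketone and addition to a doubly ortho-substituted, non-enolisable aldehyde.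

**9 ⇒ 8 ⇒ 7.** The S–O bond of the triflate and the C4a–CHO bond are cut, leading to the mirror-symmetric phenol 7. Its two ortho positions are equivalent and its para position is blocked, so formylation can give only 8, and the only free hydroxyl is the one para to the prenyl group. The neighbouring options are both ambiguous: a fully MOM-protected aldehyde would need selective removal of one of two ortho MOM groups, and C-prenylation of a trihydroxybenzaldehyde would leave the wrong hydroxyl free.

**7 ⇒ 5 ⇒ 2 + 3; 2 ⇒ 1.** The C–O bond of the phenol is cut to a C–H bond: in 5 the position para to the prenyl group is the only one without an ortho substituent, so sterically governed C–H borylation and oxidation address it alone. The prenyl C–C bond is cut to 2 and prenyl bromide (3) by lithiation between the two MOM ethers. Resorcinol (1) is preferred to phloroglucinol because it avoids a statistical mono-differentiation of three equal hydroxyls. The forward borylation must leave the trisubstituted alkene alone.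

**13 ⇒ 12 ⇒ 11 ⇒ 10.** Ring B is bought with its full substitution pattern as aldehyde 10. Protection (11), methyl Grignard addition (12) and oxidation give ketone 13. No regiochemical question arises.

## Roads not taken

**Alternative 1:** Cut C2–C3 by a Petasis–Ferrier rearrangement. The enol acetal A1, a 2-aryl-4-methylidene-1,3-benzodioxine assembled from a ring A unit and aldehyde 11, would be ionised at the acetal carbon–enol oxygen bond by a chiral acid. The enolate carbon would then reclose on the aryloxy-oxocarbenium carbon to give the protected flavanone A2, which is identical with 20.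
- Merits: the flavanone oxidation level is reached directly, without the C4 silylation, desilylation and oxidation. Aldehyde 11 is used without conversion into ketone 13. This road is several steps shorter than the chosen one.
- Weak points: C2 would be created by recombination of an ion pair whose cation is planar and strongly stabilised by the 2,4-dialkoxyaryl group. Facial control would have to come from a chiral counter-ion alone, and this is not an established reaction on this ring system. Acids strong enough to ionise the acetal also threaten the four MOM acetals and can reopen the product. The ring A partner poses the same regiochemical demand as 9.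
- Comparison: the chosen plan is longer. Against that, it sets C2 by a ketone reduction of proven reliability and never exposes C2 to an ionising medium.

**Alternative 2:** Build ring A last by a Danheiser benzannulation. Photochemical Wolff rearrangement of the diazo ketone A3, a (2S)-6-diazoacetyl-2-aryl-dihydropyranone, would give a vinylketene. This would combine with the prenyl siloxyalkyne A4 through [2+2] addition, four-electron ring opening and six-electron closure to give the 5-hydroxy-7-silyloxy flavanone A5.
- Merits: the polarity of A4 places the prenyl group on C6 between two oxygens, with no phenol differentiation at all. The C5 and C7 oxygens emerge differentiated. C2 could be set by an asymmetric hetero-Diels–Alder reaction on aldehyde 11. For the ring A regiochemistry this is the better solution.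
- Weak points: A3 combines a diazo ketone with a photoactive vinylogous ester, so other photoreactions compete. The ketene can be trapped by the enol ether or by the prenyl alkene of A4. A3 already holds the base-labile β-alkoxy ketone arrangement at C2. A4 is a sensitive reagent that must be prepared. Acidic MOM removal is still needed at the end.
- Comparison: the chosen plan takes five steps to build ring A, but every step is thermal and has close precedent, and ring closure occurs on a configurationally safe carbinol.

**Alternative 3:** Build ring B last by a Dötz benzannulation. The (2S)-2-ethynylchromanone A6, the zerovalent chromium carbene complex A7, (CO)5Cr=C(OMe)C(OtBu)=CH2, and one CO ligand would combine to give the 2'-hydroxy flavanone A8.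
- Merits: all four substituents of ring B are placed in one step with the C2' hydroxyl free. C2 could be set early on a small molecule by asymmetric conjugate alkynylation.
- Weak points: ring B is available fully substituted as 10, so a de novo construction solves no open problem. Chromium is used in stoichiometric amount. The product is a hydroquinone monoether that is easily oxidised to a quinone on decomplexation. A6 can open by retro-oxa-Michael reaction. The ring A regiochemistry must still be solved for A6.
- Comparison: this road is more convergent on ring B. The chosen plan instead buys ring B and spends its steps on the real difficulties, C2 and the ring A pattern.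

Key step: step 12

Assumption: 2,4-dihydroxy-5-methoxybenzaldehyde (10) is taken as purchasable.
Assumption: the (+)-enantiomer of Ipc2BCl is taken to direct the enolate of 13 to the Si face of aldehyde 9, giving (S) at the carbinol of 15. If the sense were reversed, only the C4 descriptors of 15–19 would change, because this centre becomes a carbonyl in step 14.

## Route

Step 1
Reactants: 1 resorcinol (benzene-1,3-diol)
Product: 2 1,3-bis(methoxymethoxy)benzene
Conditions: NaH, MOMCl, DMF, 0 °C → rt
Reagents that add atoms: chloromethyl methyl ether, COCCl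
Why: O-Alkylation of the bis-phenoxide with the chloromethyl ether (acetal protection); both hydroxyls are equivalent, so no selectivity is needed.

Step 2
Reactants: 2 1,3-bis(methoxymethoxy)benzene; 3 1-bromo-3-methylbut-2-ene (prenyl bromide)
Product: 5 1,3-bis(methoxymethoxy)-2-(3-methylbut-2-enyl)benzene, via [2,6-bis(methoxymethoxy)phenyl]lithium 4 (not isolated)
Conditions: n-BuLi, THF, 0 °C → rt; then CuI (10 mol %), 3, −78 °C → rt
Reagents that add atoms: n-butyllithium, [Li]CCCC (its lithium stands only in intermediate 4)
Why: Directed ortho-metalation removes the hydrogen between the two MOM ethers through double chelation, and the copper-assisted aryl anion should displace the primary allylic bromide (SN2) to give the linear prenyl arene.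

Step 3
Reactants: 5 1,3-bis(methoxymethoxy)-2-(3-methylbut-2-enyl)benzene
Product: 7 3,5-bis(methoxymethoxy)-4-(3-methylbut-2-enyl)phenol, via pinacol arylboronate 6 (not isolated)
Conditions: [Ir(OMe)(cod)]2 (1.5 mol %), 4,4'-di-tert-butyl-2,2'-bipyridine (3 mol %), B2pin2, THF, 60 °C; then aq. NaOH, H2O2, 0 °C → rt
Reagents that add atoms: bis(pinacolato)diboron, CC1(C)OB(OC1(C)C)B1OC(C)(C)C(C)(C)O1 (its boryl group stands only in intermediate 6); hydrogen peroxide, OO (the phenol oxygen of 7)
Why: Iridium-catalysed C–H borylation is sterically governed and should touch only the ring position with no ortho substituent, para to the prenyl group, the trisubstituted alkene being a poor partner for the iridium boryl. Alkaline peroxide then converts C–B into C–O by 1,2-aryl shift without epoxidising the alkene.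

Step 4
Reactants: 7 3,5-bis(methoxymethoxy)-4-(3-methylbut-2-enyl)phenol
Product: 8 6-hydroxy-2,4-bis(methoxymethoxy)-3-(3-methylbut-2-enyl)benzaldehyde
Conditions: MgCl2, Et3N, (CH2O)n, THF, reflux
Reagents that add atoms: formaldehyde (as paraformaldehyde), C=O
Why: Casnati–Skattebøl ortho-formylation: the magnesium phenoxide delivers formaldehyde to the ortho carbon and a second formaldehyde takes the hydride. The two ortho positions of 7 are equivalent and the para position is blocked, so only 8 can form, and the non-acidic medium spares acetals and alkene.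

Step 5
Reactants: 8 6-hydroxy-2,4-bis(methoxymethoxy)-3-(3-methylbut-2-enyl)benzaldehyde
Product: 9 2-formyl-3,5-bis(methoxymethoxy)-4-(3-methylbut-2-enyl)phenyl trifluoromethanesulfonate
Conditions: PhNTf2, Et3N, DMAP (cat.), CH2Cl2, 0 °C → rt
Reagents that add atoms: N-phenylbis(trifluoromethanesulfonimide), O=S(=O)(N(c1ccccc1)S(=O)(=O)C(F)(F)F)C(F)(F)F
Why: Mild triflyl transfer to the acidic salicylaldehyde-type phenoxide; the only free hydroxyl is the one para to the prenyl group, so the leaving group lands on the future C8a.

Step 6
Reactants: 10 2,4-dihydroxy-5-methoxybenzaldehyde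
Product: 11 5-methoxy-2,4-bis(methoxymethoxy)benzaldehyde
Conditions: NaH, MOMCl, DMF, 0 °C → rt
Reagents that add atoms: chloromethyl methyl ether, COCCl
Why: Acetal protection as in step 1; the strong base is chosen because the C2 hydroxyl is hydrogen-bonded to the aldehyde and reacts sluggishly with amine bases.

Step 7
Reactants: 11 5-methoxy-2,4-bis(methoxymethoxy)benzaldehyde
Product: 12 (RS)-1-[5-methoxy-2,4-bis(methoxymethoxy)phenyl]ethanol
Conditions: MeMgBr, THF, 0 °C; then aq. NH4Cl
Reagents that add atoms: methylmagnesium bromide, C[Mg]Br
Why: Grignard addition to the aldehyde; the carbinol is racemic, which is of no concern because it is oxidised in step 8.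

Step 8
Reactants: 12 (RS)-1-[5-methoxy-2,4-bis(methoxymethoxy)phenyl]ethanol
Product: 13 1-[5-methoxy-2,4-bis(methoxymethoxy)phenyl]ethanone
Conditions: Dess–Martin periodinane, pyridine, CH2Cl2, 0 °C → rt
Reagents that add atoms: none
Why: Dess–Martin oxidation of a benzylic secondary alcohol under buffered, near-neutral conditions that spare the acetals.

Step 9
Reactants: 13 1-[5-methoxy-2,4-bis(methoxymethoxy)phenyl]ethanone; 9 2-formyl-3,5-bis(methoxymethoxy)-4-(3-methylbut-2-enyl)phenyl trifluoromethanesulfonate
Product: 15 2-[(1S)-1-hydroxy-3-[5-methoxy-2,4-bis(methoxymethoxy)phenyl]-3-oxopropyl]-3,5-bis(methoxymethoxy)-4-(3-methylbut-2-enyl)phenyl trifluoromethanesulfonate, via diisopinocampheylboron enolate 14 (not isolated)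
Conditions: 13 (1.3 equiv), (+)-Ipc2BCl, Et3N, Et2O, 0 °C; then 9, −78 → −20 °C; then pH 7 buffer, MeOH, H2O2, 0 °C
Reagents that add atoms: (+)-B-chlorodiisopinocampheylborane, ClB([C@@H]1[C@@H](C)[C@@H]2C[C@H](C1)C2(C)C)[C@@H]1[C@@H](C)[C@@H]2C[C@H](C1)C2(C)C (its boron and isopinocampheyl groups stand only in intermediate 14)
Why: Paterson boron aldol: the chloroborane and Et3N form boron enolate 14, which adds to the non-enolisable aldehyde through a cyclic transition state, the isopinocampheyl groups being expected to favour the Si face and hence (S) at the new carbinol. The covalent boron aldolate also keeps the new oxygen from attacking the neighbouring triflate. This centre is temporary (oxidised in step 14) but makes the minor C2 epimer of step 11 a separable diastereomer.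

Step 10
Reactants: 15 2-[(1S)-1-hydroxy-3-[5-methoxy-2,4-bis(methoxymethoxy)phenyl]-3-oxopropyl]-3,5-bis(methoxymethoxy)-4-(3-methylbut-2-enyl)phenyl trifluoromethanesulfonate
Product: 16 2-[(1S)-1-(tert-butyldimethylsilyloxy)-3-[5-methoxy-2,4-bis(methoxymethoxy)phenyl]-3-oxopropyl]-3,5-bis(methoxymethoxy)-4-(3-methylbut-2-enyl)phenyl trifluoromethanesulfonate
Conditions: TBSOTf, 2,6-lutidine, CH2Cl2, −78 °C
Reagents that add atoms: tert-butyldimethylsilyl trifluoromethanesulfonate, CC(C)(C)[Si](C)(C)OS(=O)(=O)C(F)(F)F
Why: Silylation of the hindered benzylic hydroxyl with the silyl triflate and a hindered pyridine base is fast at low temperature, which should outpace retro-aldol cleavage and β-elimination and leave the MOM acetals untouched.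

Step 11
Reactants: 16 2-[(1S)-1-(tert-butyldimethylsilyloxy)-3-[5-methoxy-2,4-bis(methoxymethoxy)phenyl]-3-oxopropyl]-3,5-bis(methoxymethoxy)-4-(3-methylbut-2-enyl)phenyl trifluoromethanesulfonate
Product: 17 2-[(1S,3S)-1-(tert-butyldimethylsilyloxy)-3-hydroxy-3-[5-methoxy-2,4-bis(methoxymethoxy)phenyl]propyl]-3,5-bis(methoxymethoxy)-4-(3-methylbut-2-enyl)phenyl trifluoromethanesulfonate
Conditions: (R)-Me-CBS oxazaborolidine [(R)-1-methyl-3,3-diphenyltetrahydro-1H,3H-pyrrolo[1,2-c][1,3,2]oxazaborole] (20 mol %), catecholborane, toluene, −78 → −40 °C; then MeOH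
Reagents that add atoms: none
Why: Corey–Bakshi–Shibata reduction: the (R)-oxazaborolidine binds the ketone with the aryl group as the large substituent and directs hydride to the face that gives the (S)-carbinol (catalyst control, the mirror image of the acetophenone case with the (S)-catalyst). Catecholborane does not hydroborate the prenyl alkene at this temperature, and any (3R) epimer is a diastereomer of 17 and can be removed.

Step 12
Reactants: 17 2-[(1S,3S)-1-(tert-butyldimethylsilyloxy)-3-hydroxy-3-[5-methoxy-2,4-bis(methoxymethoxy)phenyl]propyl]-3,5-bis(methoxymethoxy)-4-(3-methylbut-2-enyl)phenyl trifluoromethanesulfonate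
Product: 18 (2S,4S)-4-(tert-butyldimethylsilyloxy)-2-[5-methoxy-2,4-bis(methoxymethoxy)phenyl]-5,7-bis(methoxymethoxy)-6-(3-methylbut-2-enyl)chromane
Conditions: Pd(OAc)2 (5 mol %), 2-(di-tert-butylphosphino)-1,1'-binaphthyl (6 mol %), Cs2CO3, toluene, 70 °C
Reagents that add atoms: none
Why: Pd(OAc)2 is reduced in the flask to a monoligated zerovalent palladium species that inserts into the C8a–OTf bond; the aryl palladium intermediate binds the C2 hydroxyl, Cs2CO3 removes its proton, and C–O reductive elimination from the seven-membered aryl palladium alkoxide releases the chroman. The closest known reaction type is the palladium-catalysed intramolecular etherification of ortho-halo- and ortho-sulfonyloxy-aryl propanols with di-tert-butyl biaryl phosphines (Buchwald–Hartwig C–O coupling), which closes 2-substituted chromans from secondary alcohols. Ring C is closed in a six-membered mode, the three sp3 carbons C4, C3 and C2 placing the oxygen within reach of the metal on C8a. No stereocentre is created: only the O–H bond at C2 is broken, so the (S) configuration from step 11 is carried into 18 unchanged, and C4 is a spectator. The step needs reductive elimination to be faster than β-hydride elimination from the benzylic alkoxide, which would give a ketone and a reduced arene; the bulky, electron-rich phosphine enforces a low-coordinate intermediate from which C–O bond formation is fast. The silyl ether on C4 rules out the competing five-membered alkoxide chelate and any retro-aldol or dehydration chemistry. The triflate has only one ortho substituent and lies meta to both acetal oxygens, so oxidative addition should not be retarded, and the weak, insoluble carbonate in toluene limits S–O cleavage of the triflate.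

Step 13
Reactants: 18 (2S,4S)-4-(tert-butyldimethylsilyloxy)-2-[5-methoxy-2,4-bis(methoxymethoxy)phenyl]-5,7-bis(methoxymethoxy)-6-(3-methylbut-2-enyl)chromane
Product: 19 (2S,4S)-2-[5-methoxy-2,4-bis(methoxymethoxy)phenyl]-5,7-bis(methoxymethoxy)-6-(3-methylbut-2-enyl)chroman-4-ol
Conditions: TBAF, THF, 0 °C → rt
Reagents that add atoms: none
Why: Fluoride-induced cleavage of the Si–O bond; aryl ethers, acetals and alkene are inert, and with no carbonyl yet in ring C the C2 centre cannot be lost by ring opening.

Step 14
Reactants: 19 (2S,4S)-2-[5-methoxy-2,4-bis(methoxymethoxy)phenyl]-5,7-bis(methoxymethoxy)-6-(3-methylbut-2-enyl)chroman-4-ol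
Product: 20 (2S)-2-[5-methoxy-2,4-bis(methoxymethoxy)phenyl]-5,7-bis(methoxymethoxy)-6-(3-methylbut-2-enyl)chroman-4-one
Conditions: Dess–Martin periodinane, pyridine, CH2Cl2, 0 °C → rt
Reagents that add atoms: none
Why: Dess–Martin oxidation of the benzylic C4 alcohol without strong acid or base, so the new flavanone is not opened to the chalcone; the temporary C4 centre disappears here.

Step 15
Reactants: 20 (2S)-2-[5-methoxy-2,4-bis(methoxymethoxy)phenyl]-5,7-bis(methoxymethoxy)-6-(3-methylbut-2-enyl)chroman-4-one
Product: 21 (2S)-2-(2,4-dihydroxy-5-methoxyphenyl)-5,7-dihydroxy-6-(3-methylbut-2-enyl)chroman-4-one (Kushenol V)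
Conditions: HCl (3 M aq.), MeOH, 40 °C
Reagents that add atoms: none
Why: Acid-catalysed acetal exchange with methanol removes the four MOM groups as dimethoxymethane; the mild temperature and short exposure are chosen to keep the prenyl group from cyclising onto a phenol and to keep the C2–O1 bond from ionising.

## Compound list

1 | resorcinol (benzene-1,3-diol) | Oc1cccc(O)c1 | starting material
2 | 1,3-bis(methoxymethoxy)benzene | COCOc1cccc(OCOC)c1 | intermediate
3 | 1-bromo-3-methylbut-2-ene (prenyl bromide) | CC(C)=CCBr | starting material
4 | [2,6-bis(methoxymethoxy)phenyl]lithium | [Li]c1c(OCOC)cccc1OCOC | intermediate (not isolated)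
5 | 1,3-bis(methoxymethoxy)-2-(3-methylbut-2-enyl)benzene | COCOc1cccc(OCOC)c1CC=C(C)C | intermediate
6 | 2-[3,5-bis(methoxymethoxy)-4-(3-methylbut-2-enyl)phenyl]-4,4,5,5-tetramethyl-1,3,2-dioxaborolane | COCOc1cc(B2OC(C)(C)C(C)(C)O2)cc(OCOC)c1CC=C(C)C | intermediate (not isolated)
7 | 3,5-bis(methoxymethoxy)-4-(3-methylbut-2-enyl)phenol | COCOc1cc(O)cc(OCOC)c1CC=C(C)C | intermediate
8 | 6-hydroxy-2,4-bis(methoxymethoxy)-3-(3-methylbut-2-enyl)benzaldehyde | O=Cc1c(O)cc(OCOC)c(CC=C(C)C)c1OCOC | intermediate
9 | 2-formyl-3,5-bis(methoxymethoxy)-4-(3-methylbut-2-enyl)phenyl trifluoromethanesulfonate | O=Cc1c(OS(=O)(=O)C(F)(F)F)cc(OCOC)c(CC=C(C)C)c1OCOC | intermediate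
10 | 2,4-dihydroxy-5-methoxybenzaldehyde | COc1cc(C=O)c(O)cc1O | starting material
11 | 5-methoxy-2,4-bis(methoxymethoxy)benzaldehyde | COc1cc(C=O)c(OCOC)cc1OCOC | intermediate
12 | (RS)-1-[5-methoxy-2,4-bis(methoxymethoxy)phenyl]ethanol (racemic) | COc1cc(C(C)O)c(OCOC)cc1OCOC | intermediate
13 | 1-[5-methoxy-2,4-bis(methoxymethoxy)phenyl]ethanone | COc1cc(C(C)=O)c(OCOC)cc1OCOC | intermediate
14 | bis[(+)-isopinocampheyl]boron enolate of 13, {1-[5-methoxy-2,4-bis(methoxymethoxy)phenyl]ethenyloxy}diisopinocampheylborane (isopinocampheyl groups from (−)-α-pinene) | C=C(OB([C@@H]1[C@@H](C)[C@@H]2C[C@H](C1)C2(C)C)[C@@H]1[C@@H](C)[C@@H]2C[C@H](C1)C2(C)C)c1cc(OC)c(OCOC)cc1OCOC | intermediate (not isolated)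
15 | 2-[(1S)-1-hydroxy-3-[5-methoxy-2,4-bis(methoxymethoxy)phenyl]-3-oxopropyl]-3,5-bis(methoxymethoxy)-4-(3-methylbut-2-enyl)phenyl trifluoromethanesulfonate | COc1cc(C(=O)C[C@H](O)c2c(OS(=O)(=O)C(F)(F)F)cc(OCOC)c(CC=C(C)C)c2OCOC)c(OCOC)cc1OCOC | intermediate
16 | 2-[(1S)-1-(tert-butyldimethylsilyloxy)-3-[5-methoxy-2,4-bis(methoxymethoxy)phenyl]-3-oxopropyl]-3,5-bis(methoxymethoxy)-4-(3-methylbut-2-enyl)phenyl trifluoromethanesulfonate | COc1cc(C(=O)C[C@H](O[Si](C)(C)C(C)(C)C)c2c(OS(=O)(=O)C(F)(F)F)cc(OCOC)c(CC=C(C)C)c2OCOC)c(OCOC)cc1OCOC | intermediate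
17 | 2-[(1S,3S)-1-(tert-butyldimethylsilyloxy)-3-hydroxy-3-[5-methoxy-2,4-bis(methoxymethoxy)phenyl]propyl]-3,5-bis(methoxymethoxy)-4-(3-methylbut-2-enyl)phenyl trifluoromethanesulfonate | COc1cc([C@@H](O)C[C@H](O[Si](C)(C)C(C)(C)C)c2c(OS(=O)(=O)C(F)(F)F)cc(OCOC)c(CC=C(C)C)c2OCOC)c(OCOC)cc1OCOC | intermediate
18 | (2S,4S)-4-(tert-butyldimethylsilyloxy)-2-[5-methoxy-2,4-bis(methoxymethoxy)phenyl]-5,7-bis(methoxymethoxy)-6-(3-methylbut-2-enyl)chromane | COc1cc([C@@H]2C[C@H](O[Si](C)(C)C(C)(C)C)c3c(cc(OCOC)c(CC=C(C)C)c3OCOC)O2)c(OCOC)cc1OCOC | intermediate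
19 | (2S,4S)-2-[5-methoxy-2,4-bis(methoxymethoxy)phenyl]-5,7-bis(methoxymethoxy)-6-(3-methylbut-2-enyl)chroman-4-ol | COc1cc([C@@H]2C[C@H](O)c3c(cc(OCOC)c(CC=C(C)C)c3OCOC)O2)c(OCOC)cc1OCOC | intermediate
20 | (2S)-2-[5-methoxy-2,4-bis(methoxymethoxy)phenyl]-5,7-bis(methoxymethoxy)-6-(3-methylbut-2-enyl)chroman-4-one | COc1cc([C@@H]2CC(=O)c3c(cc(OCOC)c(CC=C(C)C)c3OCOC)O2)c(OCOC)cc1OCOC | intermediate
21 | Kushenol V, (2S)-2-(2,4-dihydroxy-5-methoxyphenyl)-5,7-dihydroxy-6-(3-methylbut-2-enyl)chroman-4-one | COc1cc([C@@H]2CC(=O)c3c(cc(O)c(CC=C(C)C)c3O)O2)c(O)cc1O | target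

## Step count and risk

Total: 15 steps. Longest linear sequence: 12 steps (steps 1–5 and 9–15, from resorcinol). The ring B branch (steps 6–8) joins at step 9.

**Step 12 (key step).** The likely failure is β-hydride elimination from the aryl palladium alkoxide, which oxidises the C2 carbinol and reduces the C–OTf bond. S–O cleavage of the triflate before oxidative addition is the second concern.

The fallback closes ring C through C2–O1 with inversion instead.
- From 16, reduction with the (S)-enantiomer of the oxazaborolidine and catecholborane would give the C2-epimeric (1S,3R)-carbinol triflate F1.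
- Aqueous Et4NOH in dioxane would cleave the triflate to the (1S,3R)-hydroxy phenol F2.
- Mitsunobu cyclisation (PPh3, diisopropyl azodicarboxylate, THF, 0 °C) would displace the activated benzylic oxygen by the phenol with inversion, returning to the route at 18.

The weakness of this fallback is partial ionisation at the electron-rich benzylic carbon, which is why it is not the first choice.

**Step 3.** The iridium boryl or hydride species may hydroborate or isomerise the prenyl double bond in competition with arene borylation.

The fallback sets out from 2 and performs the C–H oxidation before the alkene is present.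
- Borylation of 2 under the same catalyst would give 2-[3,5-bis(methoxymethoxy)phenyl]-4,4,5,5-tetramethyl-1,3,2-dioxaborolane F3.
- Alkaline peroxide would give 3,5-bis(methoxymethoxy)phenol F4.
- Silylation (TIPSCl, imidazole, DMF) would give [3,5-bis(methoxymethoxy)phenoxy]triisopropylsilane F5.
- n-BuLi would remove the hydrogen between the two acetal oxygens to give [2,6-bis(methoxymethoxy)-4-(triisopropylsilyloxy)phenyl]lithium F6.
- Alkylation with 3 would give [3,5-bis(methoxymethoxy)-4-(3-methylbut-2-enyl)phenoxy]triisopropylsilane F7.
- TBAF would release the phenol, returning to the route at 7.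

**Step 9.** Enolisation of the aryl methyl ketone by the bulky chloroborane may be slow. β-Hydride transfer from an isopinocampheyl group would then reduce the ketone or the aldehyde. Addition to the doubly ortho-substituted aldehyde may also show low facial selectivity.

The fallback gives up control of the temporary centre.
- From 13, LDA in THF at −78 °C would give lithium 1-[5-methoxy-2,4-bis(methoxymethoxy)phenyl]ethenolate F8.
- Addition to 9 and quenching at −78 °C (before the lithium alkoxide can attack the neighbouring triflate) would give the racemic aldol adduct F9.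
- Silylation as in step 10 would give the racemic silyl ether F10.
- Reduction as in step 11 would give the (3S)-carbinol as a pair of C1 epimers F11.
- Ring closure as in step 12 would give the (2S)-chroman as a pair of C4 epimers F12.
- Desilylation would give the (2S)-chroman-4-ol as a pair of C4 epimers F13.
- Dess–Martin oxidation would make both epimers converge, returning to the route at 20.

The enantiomeric purity of 20 then rests on the reduction alone.

**Step 11.** Facial discrimination may be poor because the ortho-alkoxy aryl ketone is twisted and weakly Lewis basic, and uncatalysed reduction may compete. Traces of free borane could also attack the alkene.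

The fallback leaves boron hydrides altogether. From 16, Noyori asymmetric transfer hydrogenation with RuCl(p-cymene)[(S,S)-TsDPEN] (TsDPEN is N-(p-toluenesulfonyl)-1,2-diphenylethylenediamine) in HCO2H/Et3N should deliver the same (S)-carbinol by an outer-sphere metal hydride mechanism that does not touch isolated alkenes. It returns to the route at 17 and makes no new compound.

**Step 15.** Protic acid may add a C5 or C7 hydroxyl across the prenyl double bond. It may also erode C2 through reversible opening of ring C or ionisation of C2–O1.

The fallback avoids Brønsted acid by exchanging the acetals for silyl groups.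
- From 20, TMSOTf and 2,2'-bipyridyl in CH2Cl2 at 0 °C would convert the four aryl MOM ethers into the tetrakis(trimethylsilyl) ether of Kushenol V F14.
- Water at neutral pH would hydrolyse the silyl ethers, returning to the route at 21.

## Further compounds

F1 | step 12 | 2-[(1S,3R)-1-(tert-butyldimethylsilyloxy)-3-hydroxy-3-[5-methoxy-2,4-bis(methoxymethoxy)phenyl]propyl]-3,5-bis(methoxymethoxy)-4-(3-methylbut-2-enyl)phenyl trifluoromethanesulfonate | COc1cc([C@H](O)C[C@H](O[Si](C)(C)C(C)(C)C)c2c(OS(=O)(=O)C(F)(F)F)cc(OCOC)c(CC=C(C)C)c2OCOC)c(OCOC)cc1OCOC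
F2 | step 12 | 2-[(1S,3R)-1-(tert-butyldimethylsilyloxy)-3-hydroxy-3-[5-methoxy-2,4-bis(methoxymethoxy)phenyl]propyl]-3,5-bis(methoxymethoxy)-4-(3-methylbut-2-enyl)phenol | COc1cc([C@H](O)C[C@H](O[Si](C)(C)C(C)(C)C)c2c(O)cc(OCOC)c(CC=C(C)C)c2OCOC)c(OCOC)cc1OCOC
F3 | step 3 | 2-[3,5-bis(methoxymethoxy)phenyl]-4,4,5,5-tetramethyl-1,3,2-dioxaborolane | COCOc1cc(OCOC)cc(B2OC(C)(C)C(C)(C)O2)c1
F4 | step 3 | 3,5-bis(methoxymethoxy)phenol | COCOc1cc(O)cc(OCOC)c1
F5 | step 3 | [3,5-bis(methoxymethoxy)phenoxy]triisopropylsilane | COCOc1cc(O[Si](C(C)C)(C(C)C)C(C)C)cc(OCOC)c1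
F6 | step 3 | [2,6-bis(methoxymethoxy)-4-(triisopropylsilyloxy)phenyl]lithium | [Li]c1c(OCOC)cc(O[Si](C(C)C)(C(C)C)C(C)C)cc1OCOC
F7 | step 3 | [3,5-bis(methoxymethoxy)-4-(3-methylbut-2-enyl)phenoxy]triisopropylsilane | COCOc1cc(O[Si](C(C)C)(C(C)C)C(C)C)cc(OCOC)c1CC=C(C)C
F8 | step 9 | lithium 1-[5-methoxy-2,4-bis(methoxymethoxy)phenyl]ethenolate | [Li]OC(=C)c1cc(OC)c(OCOC)cc1OCOC
F9 | step 9 | racemic 2-[1-hydroxy-3-[5-methoxy-2,4-bis(methoxymethoxy)phenyl]-3-oxopropyl]-3,5-bis(methoxymethoxy)-4-(3-methylbut-2-enyl)phenyl trifluoromethanesulfonate | COc1cc(C(=O)CC(O)c2c(OS(=O)(=O)C(F)(F)F)cc(OCOC)c(CC=C(C)C)c2OCOC)c(OCOC)cc1OCOC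
F10 | step 9 | racemic 2-[1-(tert-butyldimethylsilyloxy)-3-[5-methoxy-2,4-bis(methoxymethoxy)phenyl]-3-oxopropyl]-3,5-bis(methoxymethoxy)-4-(3-methylbut-2-enyl)phenyl trifluoromethanesulfonate | COc1cc(C(=O)CC(O[Si](C)(C)C(C)(C)C)c2c(OS(=O)(=O)C(F)(F)F)cc(OCOC)c(CC=C(C)C)c2OCOC)c(OCOC)cc1OCOC
F11 | step 9 | 2-[(1RS,3S)-1-(tert-butyldimethylsilyloxy)-3-hydroxy-3-[5-methoxy-2,4-bis(methoxymethoxy)phenyl]propyl]-3,5-bis(methoxymethoxy)-4-(3-methylbut-2-enyl)phenyl trifluoromethanesulfonate (pair of C1 epimers) | COc1cc([C@@H](O)CC(O[Si](C)(C)C(C)(C)C)c2c(OS(=O)(=O)C(F)(F)F)cc(OCOC)c(CC=C(C)C)c2OCOC)c(OCOC)cc1OCOC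
F12 | step 9 | (2S,4RS)-4-(tert-butyldimethylsilyloxy)-2-[5-methoxy-2,4-bis(methoxymethoxy)phenyl]-5,7-bis(methoxymethoxy)-6-(3-methylbut-2-enyl)chromane (pair of C4 epimers) | COc1cc([C@@H]2CC(O[Si](C)(C)C(C)(C)C)c3c(cc(OCOC)c(CC=C(C)C)c3OCOC)O2)c(OCOC)cc1OCOC
F13 | step 9 | (2S,4RS)-2-[5-methoxy-2,4-bis(methoxymethoxy)phenyl]-5,7-bis(methoxymethoxy)-6-(3-methylbut-2-enyl)chroman-4-ol (pair of C4 epimers) | COc1cc([C@@H]2CC(O)c3c(cc(OCOC)c(CC=C(C)C)c3OCOC)O2)c(OCOC)cc1OCOC
F0 | step 11 | none | none
F14 | step 15 | (2S)-2-[5-methoxy-2,4-bis(trimethylsilyloxy)phenyl]-6-(3-methylbut-2-enyl)-5,7-bis(trimethylsilyloxy)chroman-4-one | COc1cc([C@@H]2CC(=O)c3c(cc(O[Si](C)(C)C)c(CC=C(C)C)c3O[Si](C)(C)C)O2)c(O[Si](C)(C)C)cc1O[Si](C)(C)C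
A1 | alternative 1 | 2-[5-methoxy-2,4-bis(methoxymethoxy)phenyl]-5,7-bis(methoxymethoxy)-4-methylidene-6-(3-methylbut-2-enyl)-4H-1,3-benzodioxine (racemic at the acetal carbon) | C=C1OC(c2cc(OC)c(OCOC)cc2OCOC)Oc2cc(OCOC)c(CC=C(C)C)c(OCOC)c12
A2 | alternative 1 | (2S)-2-[5-methoxy-2,4-bis(methoxymethoxy)phenyl]-5,7-bis(methoxymethoxy)-6-(3-methylbut-2-enyl)chroman-4-one (identical with 20) | COc1cc([C@@H]2CC(=O)c3c(cc(OCOC)c(CC=C(C)C)c3OCOC)O2)c(OCOC)cc1OCOC
A3 | alternative 2 | (2S)-6-(2-diazoacetyl)-2-[5-methoxy-2,4-bis(methoxymethoxy)phenyl]-2,3-dihydro-4H-pyran-4-one | COc1cc([C@@H]2CC(=O)C=C(C(=O)C=[N+]=[N-])O2)c(OCOC)cc1OCOC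
A4 | alternative 2 | triisopropyl[(5-methylhex-4-en-1-yn-1-yl)oxy]silane | CC(C)=CCC#CO[Si](C(C)C)(C(C)C)C(C)C
A5 | alternative 2 | (2S)-5-hydroxy-2-[5-methoxy-2,4-bis(methoxymethoxy)phenyl]-6-(3-methylbut-2-enyl)-7-(triisopropylsilyloxy)chroman-4-one | COc1cc([C@@H]2CC(=O)c3c(cc(O[Si](C(C)C)(C(C)C)C(C)C)c(CC=C(C)C)c3O)O2)c(OCOC)cc1OCOC
A6 | alternative 3 | (2S)-2-ethynyl-5,7-bis(methoxymethoxy)-6-(3-methylbut-2-enyl)chroman-4-one | C#C[C@@H]1CC(=O)c2c(cc(OCOC)c(CC=C(C)C)c2OCOC)O1
A7 | alternative 3 | pentacarbonyl(2-tert-butoxy-1-methoxyprop-2-en-1-ylidene)chromium, (CO)5Cr=C(OMe)C(OtBu)=CH2 | C=C(OC(C)(C)C)C(OC)=[Cr](=C=O)(=C=O)(=C=O)(=C=O)=C=O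
A8 | alternative 3 | (2S)-2-(4-tert-butoxy-2-hydroxy-5-methoxyphenyl)-5,7-bis(methoxymethoxy)-6-(3-methylbut-2-enyl)chroman-4-one | COc1cc([C@@H]2CC(=O)c3c(cc(OCOC)c(CC=C(C)C)c3OCOC)O2)c(O)cc1OC(C)(C)C
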